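The earlier runs and the new flask are calculated for substances that don't exist.

**Two questions.** Two questions stand: when, within the limit, double product is highest, and how much there is then.

all flasks: substrate 24 mM
- west: reagent 18 mM; run made earlier
- north-west: reagent 27 mM; run made earlier
- flask: reagent 36.0 mM; time 4.0 h

- west (time / h: double product / %, substrate / %): 1.00: 0.7, 90.3; 1.50: 0.7, 87.0; 2.50: 3.6, 80.8; 4.00: 6.1, 71.0
- north-west (time / h: double product / %, substrate / %): 1.00: 1.6, 86.7; 1.50: 3.1, 82.2; 2.50: 6.0, 70.5; 4.00: 12.2, 59.8

(scatter of a reading: 0.5 percentage points)

- a reading or a percentage of double product counts all its forms, free or not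
- a reading of substrate is of its free form alone

- the best time, 4.0 h at the latest, for double product
- the amount of double product, in percent of the substrate charged, at that time

**First rung.** Substrate moves first. Its loss in the north-west run, scaled in proportion to charged [reagent], gives the flask a half-life of 4.04 h, and the west run scaled likewise gives 4.05 h. That is about the 4.0 h allowed, so we expect about half of the flask's substrate to remain free at the limit.

**Second rung.** Double product lags: the north-west run reads 1.6% at 1.00 h, and it is still climbing late, from 6.0% at 2.50 h to 12.2% at 4.00 h. We see no turn, so we put the flask's best time at the limit.

**Reagent order.** North-west against west at 4.00 h gives 1.71, the reagent order (an apparent order), the power of charged [reagent] to which double product answers at a fixed time and a fixed charge of substrate. Going from 27 mM to 36.0 mM, we reckon 20.0% for the flask.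

**Forecast, result.** The forecast says 4 h and 19%, an amount lower than our figure, and for the time it gives as ground: “Nothing shows double product being consumed”. The flask gives 4.00 h and 18.2%.

    substrate + reagent → mono adduct (k = 5.10 L mol⁻¹ h⁻¹)
    substrate + double product ⇌ idle adduct, settled at all times (K = 120 L mol⁻¹)
    reagent + mono adduct → double product (k = 10.0 L mol⁻¹ h⁻¹)

**Mono adduct.** In the flask, mono adduct is made 2.37 times faster than it is used up at 1.40 h, each step taken net, but 1.05 times at 4.00 h. Between the north-west charge and the flask's, the reagent order reads 1.39, lower than the 1.71 from the two runs. Going down from west to the neighbour flask with 9.0 mM of reagent, the carried order gives 1.87%, and that flask holds 1.76% at 4.00 h.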